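The carbocyclic ring B is cut at C7–C8 and C5–C6. The key step exploits the fact that C8 of the target is the lateral methyl carbon of a 2-methyl-4-pyranone (ring A), vinylogously acidic through C8a=C4a towards the C4 carbonyl, while C5 is the carbon of an ester on the adjacent C4a. One operation (lateral deprotonation, Michael addition to tert-butyl acrylate, Dieckmann closure) should therefore build ring B with both bonds. The precursor is ethyl 6-[(Z)-heptadec-12-enyl]-2-methyl-4-oxo-4H-pyran-3-carboxylate, assembled from an acylketene and an enamine; afterwards decarboxylation and a catalyst-controlled reduction of the C5 ketone set the (S)-carbinol.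

Key step: step 6

Assumption: atoms are numbered as in a chromen-4-one (O1, chain on C2, carbonyl C4, carbinol C5, C8 next to C8a); where the monocyclic precursor is meant, its own pyranone numbering is used and marked as such.

Step 1
Reactants: 1 12-bromododecanoic acid; 2 hex-1-yne
Product: 4 octadec-13-ynoic acid, via lithium hex-1-ynide 3 (not isolated)
Conditions: 2 (2.5 equiv), n-BuLi (2.4 equiv), THF/DMPU, −78 → 0 °C; then 1, 0 → 40 °C; aq. HCl work-up
Reagents that add atoms: none
Why: SN2 alkylation of a lithium acetylide by the primary bromide of the lithium ω-bromo carboxylate, one further equivalent of acetylide serving as base for the acid, with DMPU raising the acetylide reactivity so that substitution should outrun elimination.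

Step 2
Reactants: 4 octadec-13-ynoic acid
Product: 5 (Z)-octadec-13-enoic acid
Conditions: H2 (1 atm), Pd/CaCO3 poisoned with Pb(OAc)2, quinoline, EtOAc, rt, stopped after one equivalent of H2
Reagents that add atoms: none
Why: Lindlar semihydrogenation, in which syn delivery of H2 on the lead-poisoned palladium surface should give the Z olefin while quinoline suppresses over-reduction and isomerisation.

Step 3
Reactants: 5 (Z)-octadec-13-enoic acid; 6 Meldrum's acid (2,2-dimethyl-1,3-dioxane-4,6-dione)
Product: 7 5-[(13Z)-1-hydroxyoctadec-13-en-1-ylidene]-2,2-dimethyl-1,3-dioxane-4,6-dione (enol form of the acyl Meldrum's acid)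
Conditions: DCC, DMAP, CH2Cl2, 0 °C → rt; cold aq. KHSO4 wash; used crude
Reagents that add atoms: none
Why: carbodiimide/DMAP-mediated C-acylation of Meldrum's acid (Steglich-type activation), whose product should be obtained as the stable hydrogen-bonded enol after the acidic wash.

Step 4
Reactants: 8 ethyl acetoacetate
Product: 9 ethyl (E)-3-(pyrrolidin-1-yl)but-2-enoate
Conditions: pyrrolidine (1.05 equiv), PhMe, reflux, Dean–Stark trap; distilled
Reagents that add atoms: pyrrolidine, C1CCNC1
Why: enamine condensation of a β-keto ester with a secondary amine under azeotropic removal of water, which should give the push–pull enamine as the E isomer (nitrogen trans to the ester).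

Step 5
Reactants: 7 acyl Meldrum's acid; 9 ethyl (E)-3-(pyrrolidin-1-yl)but-2-enoate
Product: 12 ethyl 6-[(Z)-heptadec-12-enyl]-2-methyl-4-oxo-4H-pyran-3-carboxylate, via acylketene 10 (not isolated), via C-acylated enaminone 11 (not isolated)
Conditions: PhMe, 100 °C, 7 added slowly to 9 (1.5 equiv); then TsOH·H2O (1.6 equiv), 60 °C
Reagents that add atoms: none
Why: acylketene–enamine synthesis of a 4-pyranone, in which thermal retro-[4+2] fragmentation of 7 gives acylketene 10, 10 acylates the nucleophilic α-carbon of enamine 9, and the diketone enol oxygen of 11 then adds to the amine-bearing carbon with expulsion of pyrrolidine, the acid stage completing the elimination and binding the amine.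

Step 6
Reactants: 12 ethyl 6-[(Z)-heptadec-12-enyl]-2-methyl-4-oxo-4H-pyran-3-carboxylate; 13 tert-butyl acrylate
Product: 16 tert-butyl 2-[(Z)-heptadec-12-enyl]-5-hydroxy-4-oxo-7,8-dihydro-4H-chromene-6-carboxylate (enol form of the β-keto ester), via lateral lithio anion 14 (not isolated), via Michael adduct enolate 15 (not isolated)
Conditions: LiN(iPr)2 (LDA, 1.1 equiv), THF, −78 °C; 13 (1.05 equiv, slow addition), −78 °C → rt; AcOH quench
Reagents that add atoms: none
Why: Proposed new method: LiN(iPr)2 should deprotonate the 2-methyl group of pyranone 12 (the future C8), and the delocalised anion 14 should add through that carbon to tert-butyl acrylate (C8–C7), giving ester enolate 15, which attacks the adjacent ethyl ester (C6–C5) and expels ethoxide; deprotonation of the resulting β-keto ester then makes the sequence irreversible. The closest known reaction type is the Staunton–Weinreb Michael–Dieckmann annulation of ortho-toluate anions, combined with the known lateral lithiation of 2-methyl-4-pyranones; the pyranone ester as toluate surrogate is the untested element, reasonable because its lateral anion is a vinylogous β-keto ester enolate. Ring B closes in a 6-exo-trig Dieckmann mode. No stereocentre is formed, since C6 ends as an enol carbon. The step needs site selectivity for the 2-methyl group over the chain methylene on pyranone C6, secured by the extra acidification through the ester, and conjugate instead of carbonyl addition, secured by the soft anion and the hindered tert-butyl ester. Closure has to outrun acrylate oligomerisation, which the intramolecular six-membered transition state and slow addition of one equivalent of 13 favour, and any 15 quenched by the acidic C8 methylene should be returned by proton exchange on warming because the enolate of 16 is the thermodynamic sink.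

Step 7
Reactants: 16 tert-butyl 2-[(Z)-heptadec-12-enyl]-5-hydroxy-4-oxo-7,8-dihydro-4H-chromene-6-carboxylate
Product: 18 2-[(Z)-heptadec-12-enyl]-7,8-dihydro-4H-chromene-4,5(6H)-dione, via β-keto acid 17 (not isolated)
Conditions: TFA/CH2Cl2 (1:4), 0 °C → rt; concentrate; PhMe, 80 °C
Reagents that add atoms: none
Why: acidolysis of the tert-butyl ester with loss of isobutene followed by thermal decarboxylation of the β-keto acid through a cyclic six-membered transition state, under conditions that should leave the Z olefin and the pyranone untouched.

Step 8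
Reactants: 18 2-[(Z)-heptadec-12-enyl]-7,8-dihydro-4H-chromene-4,5(6H)-dione
Product: 19 (5S)-2-[(Z)-heptadec-12-enyl]-5-hydroxy-5,6,7,8-tetrahydro-4H-chromen-4-one (CNP0118262.1)
Conditions: (R)-2-methyl-CBS-oxazaborolidine (0.2 equiv), catecholborane (1.8 equiv), PhMe, −78 → −40 °C; then MeOH; aqueous work-up
Reagents that add atoms: none
Why: Corey–Bakshi–Shibata reduction, in which the (R)-oxazaborolidine binds catecholborane on nitrogen and the C5 carbonyl on boron anti to the larger, fully substituted sp2 flank C4a, so that hydride should reach the Re face and C5 should emerge S by analogy with aryl alkyl ketones and α-substituted cyclic enones, while catecholborane at low temperature should neither hydroborate the isolated olefin nor reduce the pyranone carbonyl.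

Compound list
1 | 12-bromododecanoic acid | OC(=O)CCCCCCCCCCCBr | starting material
2 | hex-1-yne | CCCCC#C | starting material
3 | lithium hex-1-ynide | [Li]C#CCCCC | intermediate
4 | octadec-13-ynoic acid | CCCCC#CCCCCCCCCCCCC(=O)O | intermediate
5 | (Z)-octadec-13-enoic acid | CCCC/C=C\CCCCCCCCCCCC(=O)O | intermediate
6 | Meldrum's acid (2,2-dimethyl-1,3-dioxane-4,6-dione) | CC1(C)OC(=O)CC(=O)O1 | starting material
7 | 5-[(13Z)-1-hydroxyoctadec-13-en-1-ylidene]-2,2-dimethyl-1,3-dioxane-4,6-dione | CCCC/C=C\CCCCCCCCCCCC(O)=C1C(=O)OC(C)(C)OC1=O | intermediate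
8 | ethyl acetoacetate | CCOC(=O)CC(C)=O | starting material
9 | ethyl (E)-3-(pyrrolidin-1-yl)but-2-enoate | CCOC(=O)/C=C(\C)N1CCCC1 | intermediate
10 | (15Z)-icosa-1,15-diene-1,3-dione (acylketene) | CCCC/C=C\CCCCCCCCCCCC(=O)C=C=O | intermediate
11 | ethyl (17Z)-3,5-dioxo-2-[1-(pyrrolidin-1-yl)ethylidene]docos-17-enoate (enamine geometry not defined) | CCCC/C=C\CCCCCCCCCCCC(=O)CC(=O)C(C(=O)OCC)=C(C)N1CCCC1 | intermediate
12 | ethyl 6-[(Z)-heptadec-12-enyl]-2-methyl-4-oxo-4H-pyran-3-carboxylate | CCCC/C=C\CCCCCCCCCCCc1cc(=O)c(C(=O)OCC)c(C)o1 | intermediate
13 | tert-butyl acrylate | C=CC(=O)OC(C)(C)C | starting material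
14 | ethyl 6-[(Z)-heptadec-12-enyl]-2-(lithiomethyl)-4-oxo-4H-pyran-3-carboxylate (delocalised lateral anion, drawn as the C-lithio form) | CCCC/C=C\CCCCCCCCCCCc1cc(=O)c(C(=O)OCC)c(C[Li])o1 | intermediate
15 | lithium ester enolate of ethyl 2-(4-tert-butoxy-4-oxobutyl)-6-[(Z)-heptadec-12-enyl]-4-oxo-4H-pyran-3-carboxylate (enolate geometry not defined) | CCCC/C=C\CCCCCCCCCCCc1cc(=O)c(C(=O)OCC)c(CCC=C(O[Li])OC(C)(C)C)o1 | intermediate
16 | tert-butyl 2-[(Z)-heptadec-12-enyl]-5-hydroxy-4-oxo-7,8-dihydro-4H-chromene-6-carboxylate | CCCC/C=C\CCCCCCCCCCCc1cc(=O)c2c(o1)CCC(C(=O)OC(C)(C)C)=C2O | intermediate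
17 | 2-[(Z)-heptadec-12-enyl]-5-hydroxy-4-oxo-7,8-dihydro-4H-chromene-6-carboxylic acid | CCCC/C=C\CCCCCCCCCCCc1cc(=O)c2c(o1)CCC(C(=O)O)=C2O | intermediate
18 | 2-[(Z)-heptadec-12-enyl]-7,8-dihydro-4H-chromene-4,5(6H)-dione | CCCC/C=C\CCCCCCCCCCCc1cc(=O)c2c(o1)CCCC2=O | intermediate
19 | (5S)-2-[(Z)-heptadec-12-enyl]-5-hydroxy-5,6,7,8-tetrahydro-4H-chromen-4-one | CCCC/C=C\CCCCCCCCCCCc1cc(=O)c2c(o1)CCC[C@@H]2O | target

Total step count: 8. Longest linear sequence: 7 steps (1, 2, 3, 5, 6, 7, 8); step 4 is a one-step side branch.

Steps most likely to fail

Step 6 (labelled step). The lateral anion may condense with the ester of a second molecule, the Michael-derived enolate may be protonated before it closes, or it may start oligomerising the acrylate. The fallback uses known chemistry and sets out from compound 7. Heating 7 with commercial cyclohexane-1,3-dione (O=C1CCCC(=O)C1) in toluene should let the acylketene C-acylate the dione enol to give the triketone 2-[(Z)-3-oxoicos-15-enoyl]cyclohexane-1,3-dione F1. Treatment with TFA then closes the pyranone by cyclodehydration. Both reaction types are established: acylketene acylation of cyclic 1,3-dicarbonyl enols and acid cyclodehydration of 1,3,5-tricarbonyl compounds to 4-pyranones. The fallback comes back to the route at compound 18, before step 8.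

Step 5. Pyrrolidine released during ring closure may intercept the acylketene as a β-keto amide while 7 is still fragmenting, and acylketene dimerisation may compete with acylation of the enamine. The fallback sets out from compound 7 and avoids any amine. Thermolysis of 7 in toluene containing an excess of commercial ethyl (E)-3-ethoxybut-2-enoate should give, by hetero-Diels–Alder addition of the acylketene to the enol ether, the ketal ethyl 2-ethoxy-6-[(Z)-heptadec-12-enyl]-2-methyl-4-oxo-3,4-dihydro-2H-pyran-3-carboxylate F2. This adduct keeps its leaving group until all of 7 is consumed; TsOH then expels ethanol. The fallback comes back to the route at compound 12.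

Step 8. Facial selectivity may be eroded if the Lewis-basic pyranone carbonyl competes with the C5 carbonyl for the catalyst boron, and the reduction of the electron-rich C5 ketone may be slow. The fallback sets out from compound 18 and moves stereocontrol from the reagent to a resolution. Luche reduction (NaBH4, CeCl3·7H2O, MeOH, 0 °C) should give the racemic alcohol 2-[(Z)-heptadec-12-enyl]-5-hydroxy-5,6,7,8-tetrahydro-4H-chromen-4-one F3. Candida antarctica lipase B with vinyl acetate should then acetylate the R enantiomer, following the usual enantiopreference of lipases for secondary alcohols with one large sp2 flank, to give (5R)-2-[(Z)-heptadec-12-enyl]-4-oxo-5,6,7,8-tetrahydro-4H-chromen-5-yl acetate F4. The unreacted S alcohol is separated by chromatography, so the fallback comes back to the route at compound 19.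

Further compounds
F1 | step 6 | 2-[(Z)-3-oxoicos-15-enoyl]cyclohexane-1,3-dione | CCCC/C=C\CCCCCCCCCCCC(=O)CC(=O)C1C(=O)CCCC1=O
F2 | step 5 | ethyl 2-ethoxy-6-[(Z)-heptadec-12-enyl]-2-methyl-4-oxo-3,4-dihydro-2H-pyran-3-carboxylate (mixture of diastereomers) | CCCC/C=C\CCCCCCCCCCCC1=CC(=O)C(C(=O)OCC)C(C)(OCC)O1
F3 | step 8 | racemic 2-[(Z)-heptadec-12-enyl]-5-hydroxy-5,6,7,8-tetrahydro-4H-chromen-4-one | CCCC/C=C\CCCCCCCCCCCc1cc(=O)c2c(o1)CCCC2O
F4 | step 8 | (5R)-2-[(Z)-heptadec-12-enyl]-4-oxo-5,6,7,8-tetrahydro-4H-chromen-5-yl acetate | CCCC/C=C\CCCCCCCCCCCc1cc(=O)c2c(o1)CCC[C@H]2OC(C)=O
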